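Both cyclohexane units are enantiomeric to natural quinic acid, so each is built de novo. Everything rests on disconnecting ring B at C1–C6 and C2–C3: the quaternary C1, which carries the carboxyl carbon and the oxygen of the hindered inter-ring ester, is the α-carbon of a 2-acyloxyacrolein whose acyl group is the complete, protected ring A acid. A catalytic enantioselective Diels–Alder reaction with butadiene closes ring B, sets C1 and delivers the tertiary ester ready-made; a temporary C1-carboxyl-to-O5 γ-lactone then relays C1 to C3, C4 and C5. Ring A is made earlier by the same sequence; the caffeoyl groups are attached last, one at a time.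

Key step: step 13

Naming: "ent-quinic" means the enantiomer of natural (−)-quinic acid with quinic acid numbering (C1 bears the carboxyl; O3 and O4 cis; O5 trans to O4 and cis to the carboxyl); "ent-quinide" is its 1,5-lactone. Ring A is the acyl unit, ring B the unit esterified at O1.
Assumption: the (R)-binaphthyldiammonium salt is taken to give the (R)-configured adducts 6 and 18; if the sense of induction proves opposite, the (S)-diamine is used in steps 3 and 13.

Step 1
Reactants: 1 2,2-dimethyl-1,3-dioxan-5-one
Product: 3 2,2-dimethyl-4H-1,3-dioxin-5-yl acetate, via sodium enolate 2 (not isolated)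
Conditions: NaN(SiMe3)2, THF, −78 °C; then Ac2O, −78 → 0 °C
Reagents that add atoms: acetic anhydride, CC(=O)OC(C)=O; sodium bis(trimethylsilyl)amide, C[Si](C)(C)[N-][Si](C)(C)C.[Na+] (sodium of intermediate 2 only)
Why: Enolate O-acylation, in which the preformed sodium enolate is trapped at oxygen by acetic anhydride to give the enol acetate.

Step 2
Reactants: 3 2,2-dimethyl-4H-1,3-dioxin-5-yl acetate
Product: 4 2-acetoxyacrolein
Conditions: toluene, 110 °C, acetone distilled off
Reagents that add atoms: none
Why: Retro-hetero-Diels–Alder cycloreversion of the 4H-1,3-dioxin releases acetone and unveils the 2-acyloxyacrolein.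

Step 3
Reactants: 4 2-acetoxyacrolein; 5 buta-1,3-diene
Product: 6 (R)-1-formylcyclohex-3-en-1-yl acetate
Conditions: (R)-1,1'-binaphthyl-2,2'-diamine (5 mol %), Tf2NH (9.5 mol %), butadiene (excess), EtCN, −78 → −40 °C
Reagents that add atoms: none
Why: Enantioselective Diels–Alder reaction under chiral primary-ammonium (iminium) catalysis, in which the binaphthyl salt shields one face of the aldiminium ion and so sets C1 of ring A, while symmetrical butadiene raises no regiochemical question.

Step 4
Reactants: 6 (R)-1-formylcyclohex-3-en-1-yl acetate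
Product: 7 (R)-1-acetoxycyclohex-3-ene-1-carboxylic acid
Conditions: NaClO2, NaH2PO4, 2-methylbut-2-ene, t-BuOH/H2O, 0 °C → rt
Reagents that add atoms: sodium chlorite, [Na+].[O-]Cl=O
Why: Pinnick oxidation converts the hindered aldehyde to the acid without touching the ring alkene (hypochlorous acid is scavenged) or the quaternary stereocentre.

Step 5
Reactants: 7 (R)-1-acetoxycyclohex-3-ene-1-carboxylic acid
Product: 8 1-acetoxy-4-iodo-6-oxabicyclo[3.2.1]octan-7-one (iodine trans to the lactone oxygen; ent-quinide series)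
Conditions: I2, NaHCO3, H2O/CH2Cl2, 0 °C → rt, dark
Reagents that add atoms: iodine, II
Why: Iodolactonization, in which the carboxylate opens the iodonium ion anti to give the bridged γ-lactone, so that O5 is set cis to the carboxyl and iodine trans at C4 under control of C1; the crystalline iodolactone also allows enantiomeric enrichment.

Step 6
Reactants: 8 the iodolactone
Product: 9 7-oxo-6-oxabicyclo[3.2.1]oct-3-en-1-yl acetate
Conditions: DBU, toluene, 80 °C
Reagents that add atoms: none
Why: E2 dehydroiodination takes the anti-periplanar hydrogen at C3 because the alternative bridgehead alkene is forbidden (Bredt), which places the alkene at C3=C4.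

Step 7
Reactants: 9 the unsaturated lactone
Product: 10 1-O-acetyl-ent-quinide (cis-3,4-diol anti to the lactone bridge)
Conditions: OsO4 (2 mol %), N-methylmorpholine N-oxide, acetone/H2O, rt
Reagents that add atoms: osmium tetroxide, O=[Os](=O)(=O)=O (catalytic oxygen carrier); N-methylmorpholine N-oxide, C[N+]1([O-])CCOCC1; water, O
Why: Upjohn cis-dihydroxylation occurs on the alkene face opposite the lactone bridge, which sets O3 and O4 cis to each other and trans to O5.

Step 8
Reactants: 10 1-O-acetyl-ent-quinide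
Product: 11 1-O-acetyl-3,4-O-isopropylidene-ent-quinide
Conditions: Me2C(OMe)2, TsOH·H2O (cat.), acetone, rt
Reagents that add atoms: 2,2-dimethoxypropane, COC(C)(C)OC
Why: Acid-catalysed transketalisation gives the acetonide of the cis-3,4-diol.

Step 9
Reactants: 11 1-O-acetyl-3,4-O-isopropylidene-ent-quinide
Product: 12 3,4-O-isopropylidene-ent-quinic acid
Conditions: LiOH·H2O (5 equiv), THF/H2O, 0 → 40 °C; then 1 M HCl to pH 3–4, 0 °C; used at once
Reagents that add atoms: lithium hydroxide, [Li+].[OH-]
Why: Saponification, in which hydroxide opens the strained γ-lactone and then cleaves the tertiary acetate without affecting any stereocentre.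

Step 10
Reactants: 12 3,4-O-isopropylidene-ent-quinic acid
Product: 13 triethylsilyl 3,4-O-isopropylidene-1,5-bis-O-(triethylsilyl)-ent-quinate
Conditions: Et3SiOTf (3.5 equiv), 2,6-lutidine, CH2Cl2, −78 → 0 °C; used crude
Reagents that add atoms: triethylsilyl trifluoromethanesulfonate, CC[Si](CC)(CC)OS(=O)(=O)C(F)(F)F
Why: Silylation with a silyl triflate and a hindered base caps the tertiary hydroxyl, the secondary hydroxyl and the acid (as silyl ester) in one operation.

Step 11
Reactants: 13 the tris(triethylsilyl) compound; 1 2,2-dimethyl-1,3-dioxan-5-one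
Product: 16 2,2-dimethyl-4H-1,3-dioxin-5-yl 3,4-O-isopropylidene-1,5-bis-O-(triethylsilyl)-ent-quinate, via acid chloride 14 (not isolated), via potassium enolate 15 (not isolated)
Conditions: 13, (COCl)2, DMF (cat.), CH2Cl2, 0 °C → rt, evaporate; separately 1, KN(SiMe3)2, THF, −78 °C; then add 14, −78 → 0 °C
Reagents that add atoms: oxalyl chloride, ClC(=O)C(=O)Cl (chlorine of intermediate 14 only); potassium bis(trimethylsilyl)amide, C[Si](C)(C)[N-][Si](C)(C)C.[K+] (potassium of intermediate 15 only)
Why: Vilsmeier-type conversion of the silyl ester to the acid chloride under neutral conditions keeps the silyl ethers, and O-acylation of the dissociated potassium enolate, far less sensitive to hindrance than acylation of a tertiary alcohol, installs the future inter-ring ester.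

Step 12
Reactants: 16 the dioxinyl ester
Product: 17 3-oxoprop-1-en-2-yl 3,4-O-isopropylidene-1,5-bis-O-(triethylsilyl)-ent-quinate (the 2-acyloxyacrolein)
Conditions: toluene, 110 °C, acetone distilled off; used crude
Reagents that add atoms: none
Why: Retro-hetero-Diels–Alder cycloreversion, as in step 2.

Step 13
Reactants: 17 the 2-acyloxyacrolein; 5 buta-1,3-diene
Product: 18 (R)-1-formylcyclohex-3-en-1-yl 3,4-O-isopropylidene-1,5-bis-O-(triethylsilyl)-ent-quinate
Conditions: (R)-1,1'-binaphthyl-2,2'-diamine (10 mol %), Tf2NH (19 mol %), butadiene (excess), EtCN, −60 → −40 °C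
Reagents that add atoms: none
Why: The primary ammonium salt condenses reversibly with the aldehyde of 17 to an aldiminium ion, a second ammonium N–H hydrogen-bonds to the acyloxy carbonyl, the LUMO is lowered, butadiene adds in a concerted asynchronous [4+2] cycloaddition and hydrolysis returns the catalyst. The closest known reaction is the enantioselective Diels–Alder reaction of α-acyloxyacroleins with simple dienes under chiral primary-ammonium (iminium) catalysis, applied here to a dienophile whose acyl group is ring A. Ring B closes by intermolecular [4+2] cycloaddition, with C1–C6 and C2–C3 formed in the same step and the C4=C5 double bond left as the handle for oxygenation. The only new stereocentre, C1 of ring B, is set by the binaphthyl backbone of the catalyst, which shields one face of the iminium ion; the stereocentres of ring A lie outside the reacting π system, and a minor C1 epimer would be a diastereomer removable by chromatography. Only π-facial selectivity is needed, because butadiene is symmetrical and only the acrolein C=C is activated; the silyl ethers and the acetonide should tolerate the weakly acidic salt at low temperature.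

Step 14
Reactants: 18 the aldehyde
Product: 19 (R)-1-[(3,4-O-isopropylidene-1,5-bis-O-(triethylsilyl)-ent-quinoyl)oxy]cyclohex-3-ene-1-carboxylic acid
Conditions: NaClO2, NaH2PO4, 2-methylbut-2-ene, t-BuOH/H2O, 0 °C → rt
Reagents that add atoms: sodium chlorite, [Na+].[O-]Cl=O
Why: Pinnick oxidation gives the ring B acid chemoselectively in the presence of the alkene, esters, silyl ethers and acetonide.

Step 15
Reactants: 19 the ring B acid
Product: 20 4-iodo-7-oxo-6-oxabicyclo[3.2.1]octan-1-yl ester of the ring A acid (ring B iodolactone, iodine trans to the lactone oxygen)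
Conditions: I2, NaHCO3, H2O/CH2Cl2, 0 °C → rt, dark
Reagents that add atoms: iodine, II
Why: Iodolactonization relays C1 of ring B to C5 (oxygen cis to the carboxyl) and C4 (iodine trans) by anti opening of the iodonium ion.

Step 16
Reactants: 20 the ring B iodolactone
Product: 21 7-oxo-6-oxabicyclo[3.2.1]oct-3-en-1-yl ester of the ring A acid
Conditions: DBU, toluene, 80 °C
Reagents that add atoms: none
Why: E2 dehydroiodination away from the bridgehead gives the C3=C4 alkene of ring B; no base-labile hydroxyl is free at this stage.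

Step 17
Reactants: 21 the ring B unsaturated lactone
Product: 22 ent-quinid-1-yl 3,4-O-isopropylidene-1,5-bis-O-(triethylsilyl)-ent-quinate (ring B: 1,5-lactone with free cis-3,4-diol)
Conditions: OsO4 (2 mol %), N-methylmorpholine N-oxide, acetone/H2O, rt
Reagents that add atoms: osmium tetroxide, O=[Os](=O)(=O)=O (catalytic oxygen carrier); N-methylmorpholine N-oxide, C[N+]1([O-])CCOCC1; water, O
Why: Upjohn cis-dihydroxylation on the face opposite the lactone bridge sets O3 and O4 of ring B; it is run before any cinnamate is present, since a caffeoyl alkene would compete.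

Step 18
Reactants: 23 caffeic acid
Product: 24 (E)-3,4-diacetoxycinnamic acid
Conditions: Ac2O, pyridine, rt; aqueous work-up
Reagents that add atoms: acetic anhydride, CC(=O)OC(C)=O
Why: Acetylation of both phenols (nucleophilic acyl substitution); any mixed anhydride at the carboxyl is hydrolysed on work-up.

Step 19
Reactants: 24 (E)-3,4-diacetoxycinnamic acid
Product: 25 (E)-3,4-diacetoxycinnamoyl chloride
Conditions: (COCl)2, DMF (cat.), CH2Cl2, 0 °C → rt; evaporate, isolate as a solid under argon
Reagents that add atoms: oxalyl chloride, ClC(=O)C(=O)Cl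
Why: Vilsmeier-type chlorination through the chloroiminium ion converts the acid to the acid chloride and leaves the aryl acetates and the E-alkene untouched.

Step 20
Reactants: 22 the silylated diol lactone; 25 (E)-3,4-diacetoxycinnamoyl chloride
Product: 26 3-O-(3,4-diacetoxycinnamoyl)-ent-quinid-1-yl 3,4-O-isopropylidene-1,5-bis-O-(triethylsilyl)-ent-quinate
Conditions: 25 (1.05 equiv), pyridine, DMAP (cat.), CH2Cl2, −40 → −10 °C
Reagents that add atoms: none
Why: Esterification through the acylpyridinium ion, in which the equatorial O3 of the lactone-locked cis-diol reacts faster than the axial O4, while ring A is still fully silylated so that no other hydroxyl competes.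

Step 21
Reactants: 26 the ring B mono-ester
Product: 27 3-O-(3,4-diacetoxycinnamoyl)-ent-quinid-1-yl 3,4-O-isopropylidene-ent-quinate (free hydroxyls: O1 and O5 of ring A, O4 of ring B)
Conditions: HF·pyridine, pyridine, THF, 0 °C → rt
Reagents that add atoms: none
Why: Fluoride-mediated desilylation, driven by Si–F bond formation, under buffered conditions that leave the acetonide, the lactone, the cinnamate and the aryl acetates intact.

Step 22
Reactants: 27 the triol; 25 (E)-3,4-diacetoxycinnamoyl chloride
Product: 28 3-O-(3,4-diacetoxycinnamoyl)-ent-quinid-1-yl 5-O-(3,4-diacetoxycinnamoyl)-3,4-O-isopropylidene-ent-quinate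
Conditions: 25 (1.1 equiv), pyridine, DMAP (cat.), CH2Cl2, −20 → 0 °C
Reagents that add atoms: none
Why: Esterification through the acylpyridinium ion at the only unhindered secondary hydroxyl, O5 of ring A, in preference to the tertiary O1 of ring A and the axial O4 of ring B that is flanked by the O3 ester.

Step 23
Reactants: 28 the protected bis-ester
Product: 29 the target
Conditions: 1 M HCl (aq)/THF (1:4), rt, several days
Reagents that add atoms: water, O
Why: Acid-catalysed hydrolysis removes the acetonide and the four aryl acetates and opens the strained γ-lactone of ring B, while the cinnamate and tertiary alkyl esters hydrolyse more slowly and acidic conditions suppress acyl migration.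

Compound list
1 | 2,2-dimethyl-1,3-dioxan-5-one | CC1(C)OCC(=O)CO1 | starting material
2 | sodium 2,2-dimethyl-4H-1,3-dioxin-5-olate | CC1(C)OCC([O-])=CO1.[Na+] | intermediate
3 | 2,2-dimethyl-4H-1,3-dioxin-5-yl acetate | CC(=O)OC1=COC(C)(C)OC1 | intermediate
4 | 2-acetoxyacrolein | CC(=O)OC(=C)C=O | intermediate
5 | buta-1,3-diene | C=CC=C | starting material
6 | (R)-1-formylcyclohex-3-en-1-yl acetate | CC(=O)O[C@]1(C=O)CCC=CC1 | intermediate
7 | (R)-1-acetoxycyclohex-3-ene-1-carboxylic acid | CC(=O)O[C@]1(C(=O)O)CCC=CC1 | intermediate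
8 | 1-acetoxy-4-iodo-6-oxabicyclo[3.2.1]octan-7-one (iodine trans to lactone oxygen) | CC(=O)O[C@]1(C(=O)O2)CC[C@H](I)[C@@H]2C1 | intermediate
9 | 7-oxo-6-oxabicyclo[3.2.1]oct-3-en-1-yl acetate | CC(=O)O[C@]1(C(=O)O2)CC=C[C@@H]2C1 | intermediate
10 | 1-O-acetyl-ent-quinide | CC(=O)O[C@]1(C(=O)O2)C[C@H](O)[C@H](O)[C@@H]2C1 | intermediate
11 | 1-O-acetyl-3,4-O-isopropylidene-ent-quinide | CC(=O)O[C@]1(C(=O)O2)C[C@@H]3OC(C)(C)O[C@@H]3[C@@H]2C1 | intermediate
12 | 3,4-O-isopropylidene-ent-quinic acid | O[C@]1(C(=O)O)C[C@@H]2OC(C)(C)O[C@@H]2[C@@H](O)C1 | intermediate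
13 | triethylsilyl 3,4-O-isopropylidene-1,5-bis-O-(triethylsilyl)-ent-quinate | CC[Si](CC)(CC)O[C@]1(C(=O)O[Si](CC)(CC)CC)C[C@@H]2OC(C)(C)O[C@@H]2[C@@H](O[Si](CC)(CC)CC)C1 | intermediate
14 | 3,4-O-isopropylidene-1,5-bis-O-(triethylsilyl)-ent-quinoyl chloride | CC[Si](CC)(CC)O[C@]1(C(=O)Cl)C[C@@H]2OC(C)(C)O[C@@H]2[C@@H](O[Si](CC)(CC)CC)C1 | intermediate
15 | potassium 2,2-dimethyl-4H-1,3-dioxin-5-olate | CC1(C)OCC([O-])=CO1.[K+] | intermediate
16 | 2,2-dimethyl-4H-1,3-dioxin-5-yl 3,4-O-isopropylidene-1,5-bis-O-(triethylsilyl)-ent-quinate | CC[Si](CC)(CC)O[C@]1(C(=O)OC3=COC(C)(C)OC3)C[C@@H]2OC(C)(C)O[C@@H]2[C@@H](O[Si](CC)(CC)CC)C1 | intermediate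
17 | 3-oxoprop-1-en-2-yl 3,4-O-isopropylidene-1,5-bis-O-(triethylsilyl)-ent-quinate | CC[Si](CC)(CC)O[C@]1(C(=O)OC(=C)C=O)C[C@@H]2OC(C)(C)O[C@@H]2[C@@H](O[Si](CC)(CC)CC)C1 | intermediate
18 | (R)-1-formylcyclohex-3-en-1-yl 3,4-O-isopropylidene-1,5-bis-O-(triethylsilyl)-ent-quinate | CC[Si](CC)(CC)O[C@]1(C(=O)O[C@]3(C=O)CCC=CC3)C[C@@H]2OC(C)(C)O[C@@H]2[C@@H](O[Si](CC)(CC)CC)C1 | intermediate
19 | (R)-1-[(3,4-O-isopropylidene-1,5-bis-O-(triethylsilyl)-ent-quinoyl)oxy]cyclohex-3-ene-1-carboxylic acid | CC[Si](CC)(CC)O[C@]1(C(=O)O[C@]3(C(=O)O)CCC=CC3)C[C@@H]2OC(C)(C)O[C@@H]2[C@@H](O[Si](CC)(CC)CC)C1 | intermediate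
20 | ring B iodolactone: 4-iodo-7-oxo-6-oxabicyclo[3.2.1]octan-1-yl ester of the ring A acid | CC[Si](CC)(CC)O[C@]1(C(=O)O[C@]3(C(=O)O4)CC[C@H](I)[C@@H]4C3)C[C@@H]2OC(C)(C)O[C@@H]2[C@@H](O[Si](CC)(CC)CC)C1 | intermediate
21 | ring B unsaturated lactone: 7-oxo-6-oxabicyclo[3.2.1]oct-3-en-1-yl ester of the ring A acid | CC[Si](CC)(CC)O[C@]1(C(=O)O[C@]3(C(=O)O4)CC=C[C@@H]4C3)C[C@@H]2OC(C)(C)O[C@@H]2[C@@H](O[Si](CC)(CC)CC)C1 | intermediate
22 | ent-quinid-1-yl 3,4-O-isopropylidene-1,5-bis-O-(triethylsilyl)-ent-quinate | CC[Si](CC)(CC)O[C@]1(C(=O)O[C@]3(C(=O)O4)C[C@H](O)[C@H](O)[C@@H]4C3)C[C@@H]2OC(C)(C)O[C@@H]2[C@@H](O[Si](CC)(CC)CC)C1 | intermediate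
23 | caffeic acid | OC(=O)/C=C/c1ccc(O)c(O)c1 | starting material
24 | (E)-3,4-diacetoxycinnamic acid | CC(=O)Oc1ccc(/C=C/C(=O)O)cc1OC(C)=O | intermediate
25 | (E)-3,4-diacetoxycinnamoyl chloride | CC(=O)Oc1ccc(/C=C/C(=O)Cl)cc1OC(C)=O | intermediate
26 | 3-O-(3,4-diacetoxycinnamoyl)-ent-quinid-1-yl 3,4-O-isopropylidene-1,5-bis-O-(triethylsilyl)-ent-quinate | CC[Si](CC)(CC)O[C@]1(C(=O)O[C@]3(C(=O)O4)C[C@H](OC(=O)/C=C/c5ccc(OC(C)=O)c(OC(C)=O)c5)[C@H](O)[C@@H]4C3)C[C@@H]2OC(C)(C)O[C@@H]2[C@@H](O[Si](CC)(CC)CC)C1 | intermediate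
27 | 3-O-(3,4-diacetoxycinnamoyl)-ent-quinid-1-yl 3,4-O-isopropylidene-ent-quinate | O[C@]1(C(=O)O[C@]3(C(=O)O4)C[C@H](OC(=O)/C=C/c5ccc(OC(C)=O)c(OC(C)=O)c5)[C@H](O)[C@@H]4C3)C[C@@H]2OC(C)(C)O[C@@H]2[C@@H](O)C1 | intermediate
28 | 3-O-(3,4-diacetoxycinnamoyl)-ent-quinid-1-yl 5-O-(3,4-diacetoxycinnamoyl)-3,4-O-isopropylidene-ent-quinate | O[C@]1(C(=O)O[C@]3(C(=O)O4)C[C@H](OC(=O)/C=C/c5ccc(OC(C)=O)c(OC(C)=O)c5)[C@H](O)[C@@H]4C3)C[C@@H]2OC(C)(C)O[C@@H]2[C@@H](OC(=O)/C=C/c6ccc(OC(C)=O)c(OC(C)=O)c6)C1 | intermediate
29 | CNP0107948.1: 3-O-caffeoyl-1-O-(5-O-caffeoyl-ent-quinoyl)-ent-quinic acid | O=C(/C=C/c1ccc(O)c(O)c1)O[C@H]1C[C@@](O)(C(=O)O[C@]2(C(=O)O)C[C@H](OC(=O)/C=C/c3ccc(O)c(O)c3)[C@H](O)[C@@H](O)C2)C[C@H](O)[C@@H]1O | target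

Total step count: 23. Longest linear sequence: 21 steps (steps 1–17 and 20–23); steps 18 and 19 form a two-step side branch.

Steps most likely to fail

Step 13. Unactivated butadiene may add too slowly at the low temperature needed for facial control, a mismatched pairing between the catalyst and the chiral acyl group may erode the selectivity at C1, and the acidic salt may strip silyl or acetonide protection. The fallback gives up catalyst control and relies on separating C1 epimers. It sets out from 14 and returns at 19. Acylation of methyl pyruvate with 14 (Et3N, DMAP, CH2Cl2) should give the methyl 2-acyloxyacrylate F1. An uncatalysed thermal Diels–Alder reaction with butadiene (toluene, sealed tube, 120 °C, radical inhibitor) should give the methyl ester adduct F2 as two C1 epimers, which are diastereomers because of ring A and are separated by chromatography. SN2 demethylation with LiI in refluxing ethyl acetate, which attacks only the methyl group, then gives acid 19.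

Step 11. The neopentyl-type silyl ester may convert only partly to the chloride, and the hindered chloride may acylate the enolate slowly or at carbon while the enolate self-condenses. The fallback builds the acyloxyacrolein by carboxylate alkylation instead of acylation. It sets out from 13 and returns at 17. Brief treatment with K2CO3 in aqueous methanol at 0 °C cleaves only the silyl ester to give the bis-silylated acid F3. Cs2CO3 and allyl bromide in DMF give the allyl ester F4 by SN2 at the allyl carbon, which is insensitive to hindrance at the acyl carbon. Ozonolysis (O3, CH2Cl2, −78 °C; then Me2S) gives the 2-oxoethyl ester F5, and α-methylenation with dimethylmethylideneammonium iodide and Et3N (Mannich reaction, then elimination) gives 17.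

Step 20. Kinetic discrimination between the two hydroxyls of the ring B cis-diol may be incomplete, so that acylation at the axial O4, double acylation or base-promoted acyl migration from O3 to O4 gives regioisomer mixtures. The fallback replaces kinetic discrimination by a temporary five-membered tin acetal that activates one oxygen. It sets out from 22 and returns at 26. Heating 22 with dibutyltin oxide (Bu2SnO) in toluene with azeotropic removal of water should give the ring B 3,4-O-dibutylstannylene acetal F6. Treatment with 25 (1.0 equiv) in CH2Cl2 at 0 °C, in which the stannylene acetal of a cis-diol passes the acyl group to its equatorial oxygen, followed by work-up with dilute HCl, then gives 26.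

Further compounds
F1 | step 13 | methyl 2-[(3,4-O-isopropylidene-1,5-bis-O-(triethylsilyl)-ent-quinoyl)oxy]acrylate | CC[Si](CC)(CC)O[C@]1(C(=O)OC(=C)C(=O)OC)C[C@@H]2OC(C)(C)O[C@@H]2[C@@H](O[Si](CC)(CC)CC)C1
F2 | step 13 | methyl (R)-1-[(3,4-O-isopropylidene-1,5-bis-O-(triethylsilyl)-ent-quinoyl)oxy]cyclohex-3-ene-1-carboxylate | CC[Si](CC)(CC)O[C@]1(C(=O)O[C@]3(C(=O)OC)CCC=CC3)C[C@@H]2OC(C)(C)O[C@@H]2[C@@H](O[Si](CC)(CC)CC)C1
F3 | step 11 | 3,4-O-isopropylidene-1,5-bis-O-(triethylsilyl)-ent-quinic acid | CC[Si](CC)(CC)O[C@]1(C(=O)O)C[C@@H]2OC(C)(C)O[C@@H]2[C@@H](O[Si](CC)(CC)CC)C1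
F4 | step 11 | allyl 3,4-O-isopropylidene-1,5-bis-O-(triethylsilyl)-ent-quinate | CC[Si](CC)(CC)O[C@]1(C(=O)OCC=C)C[C@@H]2OC(C)(C)O[C@@H]2[C@@H](O[Si](CC)(CC)CC)C1
F5 | step 11 | 2-oxoethyl 3,4-O-isopropylidene-1,5-bis-O-(triethylsilyl)-ent-quinate | CC[Si](CC)(CC)O[C@]1(C(=O)OCC=O)C[C@@H]2OC(C)(C)O[C@@H]2[C@@H](O[Si](CC)(CC)CC)C1
F6 | step 20 | 3,4-O-(dibutylstannylene)-ent-quinid-1-yl 3,4-O-isopropylidene-1,5-bis-O-(triethylsilyl)-ent-quinate | CC[Si](CC)(CC)O[C@]1(C(=O)O[C@]3(C(=O)O4)C[C@@H]5O[Sn](CCCC)(CCCC)O[C@@H]5[C@@H]4C3)C[C@@H]2OC(C)(C)O[C@@H]2[C@@H](O[Si](CC)(CC)CC)C1
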